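**Remark on the chemistry:** the SMILES is read as the achiral flavone 5,2',4'-trihydroxy-6,7,8-trimethoxyflavone; 1,2,3,4-tetramethoxybenzene (1) and 2,4-bis(benzyloxy)benzaldehyde (9) are taken as commercially available.

## Structural features

Tamadone (16) is a flavone: a benzene ring A fused to a pyran-4-one ring C, with a 2,4-dihydroxyphenyl ring B on C2; it has no stereocentre. Ring A is hexasubstituted: C5 (OH), C6, C7 and C8 (OMe) carry four contiguous oxygens, and the fusion carbons C4a and C8a are bonded to the C4 carbonyl carbon and to O1. The 5-OH is peri to C4=O and hydrogen-bonded to it, which sets it apart from the other three ring A oxygens. The fragile groups are the electron-rich free phenols (the para C5/C8 oxygen pair can be oxidised to a quinone), the aryl methyl ethers towards strong Lewis acids, and the C2=C3 enone towards nucleophiles and reduction. The real difficulty is ring A: six substituents, five of them oxygens, on one benzene ring, with ring C fused at the correct pair of neighbouring carbons and one of four oxygens left unmethylated. The key step exploits the following feature: with all four oxygens at C5 to C8 as methyl ethers, ring A has a local mirror plane through the midpoints of C6–C7 and C4a–C8a. C4a and C8a can therefore be the two carbons of a symmetric aryne, which takes up the C4 acyl carbon and O1 in one operation with no regiochemical question, and the peri relation between C5–O and C4=O later singles out the one methyl ether to be removed.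

## Logic of the disconnections

**16 ⇒ 15.** The bonds cut (in the forward sense) are the O–CH3 bond at C5 and the two O–CH2Ph bonds on ring B. With C5–O methylated the four ring A oxygens become pairwise equivalent, which makes the next cut regiochemically silent, and the benzyl groups keep the ring B oxygens from adding to an aryne. The gain is a symmetric ring A and no free phenol. The forward step must cleave only the peri methyl ether and the benzyl ethers and leave the C6, C7 and C8 methyl ethers.

**15 ⇒ 8 + 12 (through 13 and 14).** The bonds cut are C4a–C4, C8a–O1 and O1–C2, which is the whole of ring C apart from the C2–C3–C4 chain. C4a and C8a are neighbours on ring A and become the triple bond of 13; because 13 is symmetric, either sense of addition gives the same product. The gain is large: a C10 and a C23 fragment are joined and ring C is formed in one operation, and the sixth substituent of ring A never has to be forced onto a pentasubstituted ring by electrophilic acylation. The forward step demands that the carboxylate of 12 adds to 13, that the resulting aryl anion transfers the acyl group to carbon before it is protonated, and that the phenoxide of 14 closes in the 6-endo sense.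

**8 ⇒ 5 (through 6 and 7).** The C–Si and O–S bonds are cut; the silyl group is delivered from oxygen to the carbon that bears bromine. The gain is a simple bromophenol. The demand is a clean bromine–lithium exchange on a hexasubstituted ring.

**5 ⇒ 4.** The C–Br bond is cut. The ring has a single free carbon, ortho to the hydroxyl, so no regiochemical choice exists. The demand is bromination without oxidation of the electron-rich phenol.

**4 ⇒ 1 (through 2 and 3).** The C–O bond of the phenol is cut. Both free positions of 1 are equivalent and each is ortho to a methoxy group, so directed metalation gives one product. The gain is a commercial symmetric arene.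

**12 ⇒ 10 (through 11).** The C–CO2H bond is cut; the acetylide carbon is the nucleophile and carbon dioxide the electrophile. The demand is that the benzyl ethers tolerate the organolithium at low temperature.

**10 ⇒ 9.** The alkyne carbon is traced back to an aldehyde by one-carbon homologation. The gain is a commercial, already protected ring B aldehyde.

## Other disconnections considered

**Alternative 1:** (the first that comes to mind) cut O1–C2 and C2–C3 by the Baker–Venkataraman route. 4 would be C-acetylated at its one free position to 1-(2-hydroxy-3,4,5,6-tetramethoxyphenyl)ethan-1-one A1, O-aroylated to ester A2, rearranged with base to the 1,3-diketone A3 and cyclodehydrated with acid to 15. The chosen plan is preferred on three grounds. Ring C costs three operations from A1 against one from 8 + 12. The acetylation that makes A1 uses a Lewis or Brønsted acid on a pentaoxygenated ring, where the methoxy group ortho to the new carbonyl is activated for cleavage by the same chelation that is wanted only once, at the end. The key bonds lie away from ring A, so the step does not address the difficulty of the target.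

**Alternative 2:** cut C4a–C5 and C8–C8a and build ring A by thermal ring expansion of a squarate adduct. The 5-lithiated 2-aryl-pyran-4-one A5 would add to dimethyl squarate A4 to give the 4-hydroxycyclobutenone A6. Heating would open A6 to a dienylketene, which closes by 6π electrocyclisation and tautomerises to the 5,8-dihydroxy-6,7-dimethoxyflavone A7, to be methylated at 8-O. The idea differentiates C5–O from C8–O by origin, but the chosen plan is preferred on mechanistic grounds. In A5 the C–Li bond is anti-periplanar to the C6–O1 bond and the leaving group is a stabilised diketonate, so ring-opening β-elimination is expected to compete with addition. The halide precursor of A5 needs halogenation at one α-carbon in the presence of the very electron-rich ring B. A7 is a para-hydroquinone that oxidises readily to the quinone. The route is also longer.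

**Alternative 3:** cut C4–C4a, closing ring C at a carbon–carbon bond. Oxa-Michael addition of 4 to methyl arylpropiolate A8 would give the (Z)-3-aryloxyacrylate A9, and Friedel–Crafts acylation at the last free carbon of ring A would give 15. The chosen plan is preferred because the acylation needs strong acid, under which the benzyl ethers of ring B and the enol ether of A9 are labile and the alkoxy-activated ring B competes as a nucleophile. It also needs two operations for ring C, whereas the aryne step needs one and runs under fluoride without acid.

Key step: step 6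

## Route

**Step 1**
Reactants: 1 1,2,3,4-tetramethoxybenzene
Product: 4 2,3,4,5-tetramethoxyphenol, via aryllithium 2 (not isolated), via dimethyl arylboronate 3 (not isolated)
Conditions: n-BuLi, TMEDA, THF, 0 °C; B(OMe)3, −78 °C → rt; 30% H2O2, AcOH, 0 °C → rt
Reagents that add atoms: hydrogen peroxide OO
Why: Directed ortho-metalation next to a methoxy group (the two free positions of 1 are equivalent), trapping as the boronate and oxidation with 1,2-aryl shift from boron to oxygen; a standard lithiation–borylation–oxidation sequence.

**Step 2**
Reactants: 4 2,3,4,5-tetramethoxyphenol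
Product: 5 2-bromo-3,4,5,6-tetramethoxyphenol
Conditions: NBS, CH2Cl2, −40 → 0 °C, dark
Reagents that add atoms: N-bromosuccinimide O=C1CCC(=O)N1Br
Why: Electrophilic aromatic bromination at the only unsubstituted ring carbon, which is ortho to the hydroxyl; anhydrous conditions and low temperature disfavour oxidation to a quinone.

**Step 3**
Reactants: 5 2-bromo-3,4,5,6-tetramethoxyphenol
Product: 8 3,4,5,6-tetramethoxy-2-(trimethylsilyl)phenyl trifluoromethanesulfonate, via aryl trimethylsilyl ether 6 (not isolated), via lithium silylphenoxide 7 (not isolated)
Conditions: HMDS, THF, 65 °C, then evaporation; n-BuLi, THF, −78 °C; Tf2O, −78 → 0 °C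
Reagents that add atoms: hexamethyldisilazane C[Si](C)(C)N[Si](C)(C)C; trifluoromethanesulfonic anhydride O=S(=O)(OS(=O)(=O)C(F)(F)F)C(F)(F)F
Why: The standard preparation of o-silylaryl triflates: O-silylation, bromine–lithium exchange followed by 1,3 O→C silyl migration (retro-Brook rearrangement) driven by phenoxide formation, then O-triflation.

**Step 4**
Reactants: 9 2,4-bis(benzyloxy)benzaldehyde
Product: 10 2,4-bis(benzyloxy)-1-(2,2-dibromoethenyl)benzene
Conditions: CBr4, PPh3, CH2Cl2, 0 °C
Reagents that add atoms: carbon tetrabromide BrC(Br)(Br)Br
Why: Corey–Fuchs dibromo-olefination, a Wittig reaction of the dibromomethylene ylide formed in the flask; benzyl ethers are inert.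

**Step 5**
Reactants: 10 2,4-bis(benzyloxy)-1-(2,2-dibromoethenyl)benzene
Product: 12 3-[2,4-bis(benzyloxy)phenyl]prop-2-ynoic acid, via lithium acetylide 11 (not isolated)
Conditions: n-BuLi (2.2 equiv), THF, −78 °C; CO2, −78 °C → rt; aq. HCl
Reagents that add atoms: carbon dioxide O=C=O
Why: Second stage of the Corey–Fuchs sequence: bromine–lithium exchange, α-elimination and 1,2-shift (Fritsch–Buttenberg–Wiechell rearrangement) give the lithium acetylide, which is carboxylated by carbon dioxide.

**Step 6**
Reactants: 8 3,4,5,6-tetramethoxy-2-(trimethylsilyl)phenyl trifluoromethanesulfonate; 12 3-[2,4-bis(benzyloxy)phenyl]prop-2-ynoic acid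
Product: 15 2-[2,4-bis(benzyloxy)phenyl]-5,6,7,8-tetramethoxy-4H-chromen-4-one, via tetramethoxybenzyne 13 (not isolated), via hydroxyaryl ynone 14 (not isolated)
Conditions: CsF, THF, 125 °C, sealed tube (8 in slight excess)
Reagents that add atoms: none
Why: Fluoride attacks silicon in 8 and triflate is lost to give aryne 13, while CsF converts 12 into its cesium carboxylate, which adds through oxygen to the aryne. The resulting 2-(acyloxy)aryl anion attacks its own ester carbonyl (4-exo-trig, a transient benzoxetene alkoxide) and the ring reopens to the phenoxide of ynone 14, so the aryne is inserted into the acyl–oxygen bond and the C8a–O1 and C4a–C4 bonds are made. The phenoxide then closes ring C by 6-endo-dig conjugate addition to the ynone β-carbon (O1–C2), and protonation at C3 gives the chromenone. The closest known reaction type is the fluoride-mediated intermolecular C–O addition of carboxylic acids to arynes, which with arylpropiolic acids leads to flavones. No stereocentre is formed. Regioselectivity of the addition to the aryne is not an issue because 13 has a mirror plane through the triple bond, so both senses of addition give the same hexasubstituted ring. Acyl transfer has to outrun protonation of the aryl anion, which the high temperature and the intramolecular four-centre geometry favour. The 6-endo closure is preferred over 5-exo (aurone) for a soft phenoxide adding in conjugate fashion to an aryl ynone whose β-carbon carries an electron-rich aryl group, and it leads to the aromatic pyranone.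

**Step 7**
Reactants: 15 2-[2,4-bis(benzyloxy)phenyl]-5,6,7,8-tetramethoxy-4H-chromen-4-one
Product: 16 Tamadone, 2-(2,4-dihydroxyphenyl)-5-hydroxy-6,7,8-trimethoxy-4H-chromen-4-one
Conditions: BCl3 (excess), C6HMe5, CH2Cl2, −78 → 0 °C; H2O
Reagents that add atoms: none
Why: Lewis-acid ether cleavage: the benzyl ethers are cleaved at low temperature with the benzyl cation trapped by pentamethylbenzene, and BCl3 chelated between C4=O and the C5 oxygen (six-membered chelate) removes only the peri methyl group. The methyl ethers at C6, C7 and C8 lack this activation and should remain; aqueous work-up frees the phenols from their borates.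

## Compound list

1 | 1,2,3,4-tetramethoxybenzene | COc1ccc(OC)c(OC)c1OC | starting material
2 | (2,3,4,5-tetramethoxyphenyl)lithium | [Li]c1cc(OC)c(OC)c(OC)c1OC | intermediate
3 | dimethyl (2,3,4,5-tetramethoxyphenyl)boronate | COB(OC)c1cc(OC)c(OC)c(OC)c1OC | intermediate
4 | 2,3,4,5-tetramethoxyphenol | COc1cc(O)c(OC)c(OC)c1OC | intermediate
5 | 2-bromo-3,4,5,6-tetramethoxyphenol | COc1c(Br)c(O)c(OC)c(OC)c1OC | intermediate
6 | (2-bromo-3,4,5,6-tetramethoxyphenoxy)trimethylsilane | COc1c(Br)c(O[Si](C)(C)C)c(OC)c(OC)c1OC | intermediate
7 | lithium 3,4,5,6-tetramethoxy-2-(trimethylsilyl)phenoxide | COc1c([Si](C)(C)C)c([O-])c(OC)c(OC)c1OC.[Li+] | intermediate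
8 | 3,4,5,6-tetramethoxy-2-(trimethylsilyl)phenyl trifluoromethanesulfonate | COc1c([Si](C)(C)C)c(OS(=O)(=O)C(F)(F)F)c(OC)c(OC)c1OC | intermediate
9 | 2,4-bis(benzyloxy)benzaldehyde | O=Cc1ccc(OCc2ccccc2)cc1OCc1ccccc1 | starting material
10 | 2,4-bis(benzyloxy)-1-(2,2-dibromoethenyl)benzene | BrC(Br)=Cc1ccc(OCc2ccccc2)cc1OCc1ccccc1 | intermediate
11 | lithium [2,4-bis(benzyloxy)phenyl]acetylide | [Li]C#Cc1ccc(OCc2ccccc2)cc1OCc1ccccc1 | intermediate
12 | 3-[2,4-bis(benzyloxy)phenyl]prop-2-ynoic acid | OC(=O)C#Cc1ccc(OCc2ccccc2)cc1OCc1ccccc1 | intermediate
13 | 3,4,5,6-tetramethoxybenzyne (1,2-didehydro-3,4,5,6-tetramethoxybenzene) | COC1=C(OC)C(OC)=C(OC)C#C1 | intermediate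
14 | 3-[2,4-bis(benzyloxy)phenyl]-1-(2-hydroxy-3,4,5,6-tetramethoxyphenyl)prop-2-yn-1-one (present as its cesium phenoxide) | COc1c(OC)c(OC)c(C(=O)C#Cc2ccc(OCc3ccccc3)cc2OCc2ccccc2)c(O)c1OC | intermediate
15 | 2-[2,4-bis(benzyloxy)phenyl]-5,6,7,8-tetramethoxy-4H-chromen-4-one | COc1c(OC)c(OC)c2c(=O)cc(-c3ccc(OCc4ccccc4)cc3OCc3ccccc3)oc2c1OC | intermediate
16 | Tamadone, 2-(2,4-dihydroxyphenyl)-5-hydroxy-6,7,8-trimethoxy-4H-chromen-4-one | COc1c(OC)c(O)c2c(=O)cc(-c3ccc(O)cc3O)oc2c1OC | target

## Step count and least certain steps

Total: 7 steps. Longest linear sequence: 5 steps (steps 1, 2, 3, 6, 7); the second branch is steps 4 and 5.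

**Step 6 (key step).** Three processes are most likely to go wrong: protonation of the 2-(acyloxy)aryl anion before acyl transfer, which stops at simple O-arylation of the acid; thermal decarboxylation of the arylpropiolate at 125 °C; and closure of the phenoxide in the 5-exo sense. The fallback sets out from 4 and 10 and comes back at 15. 4 is iodinated at its free position (NIS, MeCN) to 2-iodo-3,4,5,6-tetramethoxyphenol F1. 10 is treated with n-BuLi and quenched with aqueous NH4Cl to give 2,4-bis(benzyloxy)-1-ethynylbenzene F2. The two are joined by carbonylative Sonogashira coupling with cyclisation (PdCl2(PPh3)2, CO, Et2NH, heat), which passes through 14 and closes it to 15 via the amine adduct.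

**Step 7.** The likely failures are incomplete cleavage of the peri methyl ether at low temperature, or, with forcing, further demethylation at C6 once the C5 oxygen is bound to boron, and C-benzylation of ring B if the scavenger is inefficient. The fallback sets out from 15 and comes back at 16. Hydrogenolysis (H2, Pd/C, EtOAc/THF) removes the benzyl groups to give 2-(2,4-dihydroxyphenyl)-5,6,7,8-tetramethoxy-4H-chromen-4-one F3. The peri methyl ether is then cleaved separately under chelation control with AlCl3 in MeCN.

**Step 3.** The likely failures are slow bromine–lithium exchange or incomplete silyl migration on the crowded ring, and loss of silicon from the electron-rich arene on work-up. The fallback sets out from 1 (through 2) and comes back at 8. 2 is quenched with Me3SiCl to give trimethyl(2,3,4,5-tetramethoxyphenyl)silane F4. A second directed lithiation at the last ring hydrogen (n-BuLi, TMEDA), then B(OMe)3 and basic H2O2, gives 3,4,5,6-tetramethoxy-2-(trimethylsilyl)phenol F5, which is triflated (Tf2O, pyridine) to 8. This also bypasses step 2.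

**Step 2.** The likely failure is oxidation of the para-methoxyphenol to a quinone by the brominating agent instead of ring substitution. The fallback sets out from 1 and comes back at 5. 1 is brominated twice (Br2, CH2Cl2) to 1,2-dibromo-3,4,5,6-tetramethoxybenzene F6. One bromine is exchanged with i-PrMgCl·LiCl (THF, −20 °C), and the arylmagnesium is borylated with B(OMe)3 and oxidised with basic H2O2 to 5.

## Further compounds

F1 | step 6 | 2-iodo-3,4,5,6-tetramethoxyphenol | COc1c(I)c(O)c(OC)c(OC)c1OC
F2 | step 6 | 2,4-bis(benzyloxy)-1-ethynylbenzene | C#Cc1ccc(OCc2ccccc2)cc1OCc1ccccc1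
F3 | step 7 | 2-(2,4-dihydroxyphenyl)-5,6,7,8-tetramethoxy-4H-chromen-4-one | COc1c(OC)c(OC)c2c(=O)cc(-c3ccc(O)cc3O)oc2c1OC
F4 | step 3 | trimethyl(2,3,4,5-tetramethoxyphenyl)silane | COc1cc([Si](C)(C)C)c(OC)c(OC)c1OC
F5 | step 3 | 3,4,5,6-tetramethoxy-2-(trimethylsilyl)phenol | COc1c([Si](C)(C)C)c(O)c(OC)c(OC)c1OC
F6 | step 2 | 1,2-dibromo-3,4,5,6-tetramethoxybenzene | COc1c(Br)c(Br)c(OC)c(OC)c1OC
A1 | alternative 1 | 1-(2-hydroxy-3,4,5,6-tetramethoxyphenyl)ethan-1-one | CC(=O)c1c(O)c(OC)c(OC)c(OC)c1OC
A2 | alternative 1 | 2-acetyl-3,4,5,6-tetramethoxyphenyl 2,4-bis(benzyloxy)benzoate | CC(=O)c1c(OC(=O)c2ccc(OCc3ccccc3)cc2OCc2ccccc2)c(OC)c(OC)c(OC)c1OC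
A3 | alternative 1 | 1-[2,4-bis(benzyloxy)phenyl]-3-(2-hydroxy-3,4,5,6-tetramethoxyphenyl)propane-1,3-dione | O=C(CC(=O)c1c(O)c(OC)c(OC)c(OC)c1OC)c1ccc(OCc2ccccc2)cc1OCc1ccccc1
A4 | alternative 2 | dimethyl squarate (3,4-dimethoxycyclobut-3-ene-1,2-dione) | COC1=C(OC)C(=O)C1=O
A5 | alternative 2 | 2-[2,4-bis(benzyloxy)phenyl]-5-lithio-4H-pyran-4-one | [Li]c1coc(-c2ccc(OCc3ccccc3)cc2OCc2ccccc2)cc1=O
A6 | alternative 2 | 4-{6-[2,4-bis(benzyloxy)phenyl]-4-oxo-4H-pyran-3-yl}-4-hydroxy-2,3-dimethoxycyclobut-2-en-1-one (racemic) | COC1=C(OC)C(O)(c2coc(-c3ccc(OCc4ccccc4)cc3OCc3ccccc3)cc2=O)C1=O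
A7 | alternative 2 | 2-[2,4-bis(benzyloxy)phenyl]-5,8-dihydroxy-6,7-dimethoxy-4H-chromen-4-one | COc1c(OC)c(O)c2c(=O)cc(-c3ccc(OCc4ccccc4)cc3OCc3ccccc3)oc2c1O
A8 | alternative 3 | methyl 3-[2,4-bis(benzyloxy)phenyl]prop-2-ynoate | COC(=O)C#Cc1ccc(OCc2ccccc2)cc1OCc1ccccc1
A9 | alternative 3 | methyl (Z)-3-[2,4-bis(benzyloxy)phenyl]-3-(2,3,4,5-tetramethoxyphenoxy)prop-2-enoate | COC(=O)/C=C(\Oc1cc(OC)c(OC)c(OC)c1OC)c1ccc(OCc2ccccc2)cc1OCc1ccccc1
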